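**Retrosynthetic overview**

1. Ring C (cyclobutane, C4–C10) is closed last. Ring A, as a 1-siloxy-1,3-diene made in the flask from β,γ-enone 22, attacks the tertiary carbon of a 9α,10α-epoxide anti to oxygen. This is the himachalyl→longipinyl closure in epoxide-initiated form. It gives the free 9-OH, the C10 quaternary centre and the enone in one operation, with both esters already in place.
2. 22 comes from a cis-fused 4,10-seco-longipinadiene (himachalane skeleton) by hydroxyl-directed epoxidation, acylation and C–B→C=O. Ring B comes from ring-closing metathesis (C9=C10).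
3. C7/C8 come from a reagent-controlled (Z)-γ-alkoxyallylboration of a neopentyl aldehyde.
4. Ring A comes from a catalytic enantioselective endo Diels–Alder reaction of diene 3 with β-boryl enone 6. It sets cis C5/C11, places C3=C4 and puts boron on C1 as a latent ketone.
5. Order of ring formation: A (six) → B (seven) → C (four).

Assumption: 1, 2, 4, 5, 10, 14 and 19 are catalogue chemicals. Atom numbers in all names are those of the target (ring atoms C1–C11, C12 on C3, C13/C14 on C6, C15 on C10). α is the face carrying H-5 and H-11. Bpin = 4,4,5,5-tetramethyl-1,3,2-dioxaborolan-2-yl, angeloyl = (2Z)-2-methylbut-2-enoyl, isovaleroyl = 3-methylbutanoyl, MOM = methoxymethyl, Ipc = isopinocampheyl from (−)-α-pinene.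

**Route**

Step 1
Reactants: 1 methyl 2,2-dimethyl-3-oxopropanoate; 2 diethyl (2-methylprop-2-en-1-yl)phosphonate
Product: 3 methyl (3E)-2,2,5-trimethylhexa-3,5-dienoate
Conditions: 2, n-BuLi, THF/DMPU, −78 °C; then 1, −78 °C → reflux
Reagents that add atoms: none
Why: Horner–Wadsworth–Emmons olefination of a non-enolisable aldehyde with the allylic phosphonate anion gives the (E)-1,3-diene C2=C3(CH3)–C4=C5–C6(CH3)2–C7 by trans-selective loss of phosphate.

Step 2
Reactants: 4 4,4,5,5-tetramethyl-2-vinyl-1,3,2-dioxaborolane; 5 but-3-en-2-one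
Product: 6 (3E)-4-Bpin-but-3-en-2-one
Conditions: second-generation Hoveyda–Grubbs catalyst RuCl2(H2IMes)(=CH-C6H4-2-O-i-Pr) (3 mol%), 5 (3 equiv), CH2Cl2, 40 °C
Reagents that add atoms: none
Why: olefin cross-metathesis of a vinyl boronate with an enone is thermodynamically E-selective and is driven by loss of ethene.

Step 3
Reactants: 3 methyl (3E)-2,2,5-trimethylhexa-3,5-dienoate; 6 (3E)-4-Bpin-but-3-en-2-one
Product: 7 methyl 2-[(1S,5S,6R)-6-acetyl-3-methyl-5-Bpin-cyclohex-2-en-1-yl]-2-methylpropanoate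
Conditions: (S)-3,3-diphenyl-1-(2-methylphenyl)tetrahydro-1H,3H-pyrrolo[1,2-c][1,3,2]oxazaborole (20 mol%), AlBr3 (16 mol%), CH2Cl2, −78 → −40 °C
Reagents that add atoms: none
Why: Lewis-acid-catalysed Diels–Alder reaction (Corey oxazaborolidinium type) in which the coordinated acetyl group is endo and the boron-bearing β-carbon (C1) bonds to the unsubstituted diene terminus C2, so that C5–C6 and C11–acetyl are cis, C1–B is trans to the acetyl (E-dienophile geometry retained), the ring olefin sits at C3=C4, and the catalyst blocks one enone face to fix the absolute configuration at C5, C11 and C1.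

Step 4
Reactants: 7 methyl 2-[(1S,5S,6R)-6-acetyl-3-methyl-5-Bpin-cyclohex-2-en-1-yl]-2-methylpropanoate
Product: 8 methyl 2-methyl-2-[(1S,5S,6R)-3-methyl-6-(prop-1-en-2-yl)-5-Bpin-cyclohex-2-en-1-yl]propanoate
Conditions: Zn, CH2Br2, TiCl4, THF/CH2Cl2, 0 °C → rt
Reagents that add atoms: dibromomethane, BrCBr
Why: Takai–Lombardo methylenation with a non-basic zinc–titanium methylidene converts the methyl ketone into the isopropenyl group without epimerising the adjacent C11 and without touching the ester or the boronate.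

Step 5
Reactants: 8 methyl 2-methyl-2-[(1S,5S,6R)-3-methyl-6-(prop-1-en-2-yl)-5-Bpin-cyclohex-2-en-1-yl]propanoate
Product: 9 2-methyl-2-[(1S,5S,6R)-3-methyl-6-(prop-1-en-2-yl)-5-Bpin-cyclohex-2-en-1-yl]propanal
Conditions: i-Bu2AlH (1.1 equiv), CH2Cl2, −78 °C; aq. KNaC4H4O6 work-up
Reagents that add atoms: none
Why: partial reduction, because the hindered α,α-dimethyl ester gives a tetrahedral aluminium hemiacetal that survives at −78 °C and releases the aldehyde only on work-up, while the pinacol boronate and the alkenes are inert at this temperature.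

Step 6
Reactants: 9 2-methyl-2-[(1S,5S,6R)-3-methyl-6-(prop-1-en-2-yl)-5-Bpin-cyclohex-2-en-1-yl]propanal; 10 3-(methoxymethoxy)prop-1-ene
Product: 13 (3S,4S)-4-(methoxymethoxy)-2-methyl-2-[(1S,5S,6R)-3-methyl-6-(prop-1-en-2-yl)-5-Bpin-cyclohex-2-en-1-yl]hex-5-en-3-ol, via allylborane reagent 11 (not isolated), via borinate adduct 12 (not isolated)
Conditions: 10, s-BuLi, THF, −78 °C; (+)-Ipc2BOMe; BF3·OEt2; then 9, −78 °C; HOCH2CH2NH2, 0 °C → rt
Reagents that add atoms: none
Why: Brown (Z)-γ-alkoxyallylboration through a chair transition state, in which the Z geometry gives the syn (threo) C7/C8 relationship and the Ipc groups from (−)-α-pinene direct attack on the Re face of the aldehyde, setting C7 (S) and C8 (S) under reagent control.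

Step 7
Reactants: 13 (3S,4S)-4-(methoxymethoxy)-2-methyl-2-[(1S,5S,6R)-3-methyl-6-(prop-1-en-2-yl)-5-Bpin-cyclohex-2-en-1-yl]hex-5-en-3-ol; 14 (2Z)-2-methylbut-2-enoic anhydride
Product: 15 (3S,4S)-4-(methoxymethoxy)-2-methyl-2-[(1S,5S,6R)-3-methyl-6-(prop-1-en-2-yl)-5-Bpin-cyclohex-2-en-1-yl]hex-5-en-3-yl (2Z)-2-methylbut-2-enoate
Conditions: LiN(SiMe3)2 (1.1 equiv), THF, −78 °C; then 14, −78 → 0 °C
Reagents that add atoms: none
Why: O-acylation of the lithium alkoxide by the anhydride at low temperature esterifies the hindered neopentyl carbinol without Z→E isomerisation of the angeloyl group.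

Step 8
Reactants: 15 (3S,4S)-4-(methoxymethoxy)-2-methyl-2-[(1S,5S,6R)-3-methyl-6-(prop-1-en-2-yl)-5-Bpin-cyclohex-2-en-1-yl]hex-5-en-3-yl (2Z)-2-methylbut-2-enoate
Product: 16 7β-angeloyloxy-8α-(methoxymethoxy)-1α-Bpin-4,10-seco-longipina-3,9-diene
Conditions: second-generation Grubbs catalyst RuCl2(H2IMes)(PCy3)(=CHPh) (10 mol%), toluene, 80 °C
Reagents that add atoms: none
Why: ring-closing metathesis of the isopropenyl and vinyl groups closes ring B as the trisubstituted C9=C10 cycloheptene with loss of ethene, and the cis C5/C11 relationship from step 3 makes the bicycle cis-fused.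

Step 9
Reactants: 16 7β-angeloyloxy-8α-(methoxymethoxy)-1α-Bpin-4,10-seco-longipina-3,9-diene
Product: 17 7β-angeloyloxy-8α-hydroxy-1α-Bpin-4,10-seco-longipina-3,9-diene
Conditions: ZnBr2, n-PrSH, CH2Cl2, 0 °C, 10 min
Reagents that add atoms: none
Why: Lewis-acid-promoted acetal cleavage in which the thiol traps the methoxymethyl cation frees the allylic 8-OH while the esters, the boronate and the alkenes are untouched.

Step 10
Reactants: 17 7β-angeloyloxy-8α-hydroxy-1α-Bpin-4,10-seco-longipina-3,9-diene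
Product: 18 7β-angeloyloxy-9α,10α-epoxy-8α-hydroxy-1α-Bpin-4,10-seco-longipin-3-ene
Conditions: VO(acac)2 (5 mol%), t-BuOOH (1.2 equiv), CH2Cl2, 0 °C
Reagents that add atoms: tert-butyl hydroperoxide, CC(C)(C)OO
Why: vanadium-catalysed hydroxyl-directed epoxidation, in which the 8α-OH delivers the peroxide to its own face of C9=C10 (also the convex face) to give the 9α,10α-epoxide and so sets C9 and C10, while the undirected C3=C4 and angelate olefins do not react.

Step 11
Reactants: 18 7β-angeloyloxy-9α,10α-epoxy-8α-hydroxy-1α-Bpin-4,10-seco-longipin-3-ene; 19 3-methylbutanoic anhydride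
Product: 20 7β-angeloyloxy-9α,10α-epoxy-8α-isovaleroyloxy-1α-Bpin-4,10-seco-longipin-3-ene
Conditions: 19, Et3N, DMAP (10 mol%), CH2Cl2, 0 °C → rt
Reagents that add atoms: none
Why: DMAP-catalysed acyl transfer (Steglich-type acylation) to the only free hydroxyl.

Step 12
Reactants: 20 7β-angeloyloxy-9α,10α-epoxy-8α-isovaleroyloxy-1α-Bpin-4,10-seco-longipin-3-ene
Product: 21 7β-angeloyloxy-9α,10α-epoxy-8α-isovaleroyloxy-4,10-seco-longipin-3-en-1α-ol
Conditions: NaBO3·4H2O, THF/H2O, rt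
Reagents that add atoms: sodium perborate NaBO3, [Na+].[O-]OB=O
Why: perborate oxidation of the C–B bond (1,2-shift of carbon from boron to oxygen with retention) unmasks the C1 hydroxyl under mild conditions that spare the epoxide and both esters.

Step 13
Reactants: 21 7β-angeloyloxy-9α,10α-epoxy-8α-isovaleroyloxy-4,10-seco-longipin-3-en-1α-ol
Product: 22 7β-angeloyloxy-9α,10α-epoxy-8α-isovaleroyloxy-4,10-seco-longipin-3-en-1-one
Conditions: Dess–Martin periodinane, NaHCO3, CH2Cl2, 0 °C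
Reagents that add atoms: none
Why: Dess–Martin oxidation under buffered non-enolising conditions gives the β,γ-unsaturated ketone without conjugation of C3=C4, epimerisation of C11 or β-elimination of the epoxide.

Step 14
Reactants: 22 7β-angeloyloxy-9α,10α-epoxy-8α-isovaleroyloxy-4,10-seco-longipin-3-en-1-one
Product: 25 (4R,5S,7S,8S,9S,10R,11R)-7-angeloyloxy-9-hydroxy-8-isovaleroyloxy-longipin-2-en-1-one, via silyl dienol ether 23 (not isolated), via O-silyl cycloadduct 24 (not isolated)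
Conditions: Me3SiOTf (2.2 equiv), i-Pr2NEt (1.2 equiv), CH2Cl2, −78 → −40 °C; then 0.5 mol/L aq. HCl, THF, 0 °C
Reagents that add atoms: none
Why: Proposed new method: soft enolisation removes the doubly activated H-2 (α to C=O and allylic) rather than H-11 to give 1-siloxy-1,3-diene 23, whose terminal carbon C4 attacks the silyl-activated epoxide at tertiary C10 anti to the C–O bond (4-exo-tet in the Baldwin-favoured enol-exo mode, with the cis ring fusion holding C10 over C4 and epoxide strain paying for the cyclobutane), which sets C4 and C10 with inversion at C10, leaves O-9 as silyl ether 24 that is hydrolysed on work-up and restores the enone by loss of the silyl group, the closest known reaction types being the vinylogous Mukaiyama reaction, Lewis-acid epoxide-initiated cation–olefin cyclisations terminated by silyl enol ethers, one-pot enol-silane formation/Mukaiyama addition with a silyl triflate plus amine, and the Stork epoxynitrile 4-exo closure of cyclobutanes at fully substituted epoxide carbons.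

**Compound list**

1 | methyl 2,2-dimethyl-3-oxopropanoate | COC(=O)C(C)(C)C=O | starting material
2 | diethyl (2-methylprop-2-en-1-yl)phosphonate | CCOP(=O)(CC(C)=C)OCC | starting material
3 | methyl (3E)-2,2,5-trimethylhexa-3,5-dienoate | COC(=O)C(C)(C)/C=C/C(C)=C | intermediate
4 | 4,4,5,5-tetramethyl-2-vinyl-1,3,2-dioxaborolane | C=CB1OC(C)(C)C(C)(C)O1 | starting material
5 | but-3-en-2-one | CC(=O)C=C | starting material
6 | (3E)-4-Bpin-but-3-en-2-one | CC(=O)/C=C/B1OC(C)(C)C(C)(C)O1 | intermediate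
7 | methyl 2-[(1S,5S,6R)-6-acetyl-3-methyl-5-Bpin-cyclohex-2-en-1-yl]-2-methylpropanoate (side chain and acetyl cis, boron trans to acetyl) | CC(=O)[C@@H]1[C@@H](B2OC(C)(C)C(C)(C)O2)CC(C)=C[C@@H]1C(C)(C)C(=O)OC | intermediate
8 | methyl 2-methyl-2-[(1S,5S,6R)-3-methyl-6-(prop-1-en-2-yl)-5-Bpin-cyclohex-2-en-1-yl]propanoate | C=C(C)[C@@H]1[C@@H](B2OC(C)(C)C(C)(C)O2)CC(C)=C[C@@H]1C(C)(C)C(=O)OC | intermediate
9 | 2-methyl-2-[(1S,5S,6R)-3-methyl-6-(prop-1-en-2-yl)-5-Bpin-cyclohex-2-en-1-yl]propanal | C=C(C)[C@@H]1[C@@H](B2OC(C)(C)C(C)(C)O2)CC(C)=C[C@@H]1C(C)(C)C=O | intermediate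
10 | 3-(methoxymethoxy)prop-1-ene (allyl MOM ether) | C=CCOCOC | starting material
11 | [(2Z)-3-(methoxymethoxy)prop-2-en-1-yl]diisopinocampheylborane (Ipc from (−)-α-pinene) | COCO/C=C\CB([C@H]1C[C@H]2C[C@@H]([C@@H]1C)C2(C)C)[C@H]1C[C@H]2C[C@@H]([C@@H]1C)C2(C)C | intermediate (not isolated)
12 | diisopinocampheylborinate (O–BIpc2) of alcohol 13 | C=C(C)[C@@H]1[C@@H](B2OC(C)(C)C(C)(C)O2)CC(C)=C[C@@H]1C(C)(C)[C@H](OB([C@H]3C[C@H]4C[C@@H]([C@@H]3C)C4(C)C)[C@H]3C[C@H]4C[C@@H]([C@@H]3C)C4(C)C)[C@@H](OCOC)C=C | intermediate (not isolated)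
13 | (3S,4S)-4-(methoxymethoxy)-2-methyl-2-[(1S,5S,6R)-3-methyl-6-(prop-1-en-2-yl)-5-Bpin-cyclohex-2-en-1-yl]hex-5-en-3-ol (chain C3 = C7, chain C4 = C8) | C=C(C)[C@@H]1[C@@H](B2OC(C)(C)C(C)(C)O2)CC(C)=C[C@@H]1C(C)(C)[C@H](O)[C@@H](OCOC)C=C | intermediate
14 | (2Z)-2-methylbut-2-enoic anhydride (angelic anhydride) | C/C=C(/C)C(=O)OC(=O)/C(C)=C\C | starting material
15 | angelate of 13: (3S,4S)-4-(methoxymethoxy)-2-methyl-2-[(1S,5S,6R)-3-methyl-6-(prop-1-en-2-yl)-5-Bpin-cyclohex-2-en-1-yl]hex-5-en-3-yl (2Z)-2-methylbut-2-enoate | C=C(C)[C@@H]1[C@@H](B2OC(C)(C)C(C)(C)O2)CC(C)=C[C@@H]1C(C)(C)[C@H](OC(=O)/C(C)=C\C)[C@@H](OCOC)C=C | intermediate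
16 | 7β-angeloyloxy-8α-(methoxymethoxy)-1α-Bpin-4,10-seco-longipina-3,9-diene (cis-fused, H-5 and H-11 α, boron cis to H-11) | C/C=C(/C)C(=O)O[C@@H]1[C@@H](OCOC)C=C(C)[C@@H]2[C@@H](B3OC(C)(C)C(C)(C)O3)CC(C)=C[C@@H]2C1(C)C | intermediate
17 | 7β-angeloyloxy-8α-hydroxy-1α-Bpin-4,10-seco-longipina-3,9-diene | C/C=C(/C)C(=O)O[C@@H]1[C@@H](O)C=C(C)[C@@H]2[C@@H](B3OC(C)(C)C(C)(C)O3)CC(C)=C[C@@H]2C1(C)C | intermediate
18 | 7β-angeloyloxy-9α,10α-epoxy-8α-hydroxy-1α-Bpin-4,10-seco-longipin-3-ene | C/C=C(/C)C(=O)O[C@@H]1[C@@H](O)[C@H]2O[C@@]2(C)[C@@H]3[C@@H](B4OC(C)(C)C(C)(C)O4)CC(C)=C[C@@H]3C1(C)C | intermediate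
19 | 3-methylbutanoic anhydride (isovaleric anhydride) | CC(C)CC(=O)OC(=O)CC(C)C | starting material
20 | 7β-angeloyloxy-9α,10α-epoxy-8α-isovaleroyloxy-1α-Bpin-4,10-seco-longipin-3-ene | C/C=C(/C)C(=O)O[C@@H]1[C@@H](OC(=O)CC(C)C)[C@H]2O[C@@]2(C)[C@@H]3[C@@H](B4OC(C)(C)C(C)(C)O4)CC(C)=C[C@@H]3C1(C)C | intermediate
21 | 7β-angeloyloxy-9α,10α-epoxy-8α-isovaleroyloxy-4,10-seco-longipin-3-en-1α-ol | C/C=C(/C)C(=O)O[C@@H]1[C@@H](OC(=O)CC(C)C)[C@H]2O[C@@]2(C)[C@@H]3[C@@H](O)CC(C)=C[C@@H]3C1(C)C | intermediate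
22 | 7β-angeloyloxy-9α,10α-epoxy-8α-isovaleroyloxy-4,10-seco-longipin-3-en-1-one (β,γ-unsaturated ketone) | C/C=C(/C)C(=O)O[C@@H]1[C@@H](OC(=O)CC(C)C)[C@H]2O[C@@]2(C)[C@@H]3C(=O)CC(C)=C[C@@H]3C1(C)C | intermediate
23 | 7β-angeloyloxy-9α,10α-epoxy-8α-isovaleroyloxy-1-(trimethylsilyloxy)-4,10-seco-longipina-1,3-diene | C/C=C(/C)C(=O)O[C@@H]1[C@@H](OC(=O)CC(C)C)[C@H]2O[C@@]2(C)[C@@H]3C(O[Si](C)(C)C)=CC(C)=C[C@@H]3C1(C)C | intermediate (not isolated)
24 | 7β-angeloyloxy-8α-isovaleroyloxy-9α-(trimethylsilyloxy)longipin-2-en-1-one | C/C=C(/C)C(=O)O[C@@H]1[C@@H](OC(=O)CC(C)C)[C@@H](O[Si](C)(C)C)[C@@]2(C)[C@@H]3C(=O)C=C(C)[C@H]2[C@@H]3C1(C)C | intermediate (not isolated)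
25 | (4R,5S,7S,8S,9S,10R,11R)-7-angeloyloxy-9-hydroxy-8-isovaleroyloxy-longipin-2-en-1-one (7β-angeloyloxy-8α-isovaleroyloxy-9α-hydroxy) | C/C=C(/C)C(=O)O[C@@H]1[C@@H](OC(=O)CC(C)C)[C@@H](O)[C@@]2(C)[C@@H]3C(=O)C=C(C)[C@H]2[C@@H]3C1(C)C | target

**Totals**

Total step count: 14. Longest linear sequence: 13 steps (1 → 25 through steps 1 and 3–14; step 2 is a one-step branch).

**Steps most likely to fail, with fallbacks**

Step 14 is the least precedented step. The silyl-activated epoxide may instead eliminate to an allylic silyl ether, suffer a 1,2-hydride shift to the C9 ketone, or be opened by the C8 ester. The fallback sets out from alcohol 21 and changes both the nucleophile and the termination. BF3·OEt2 in CH2Cl2 at −78 °C lets the isolated C3=C4 olefin itself attack C10 in an epoxide-initiated cation–olefin cyclisation, ending with loss of H-2. This gives 7β-angeloyloxy-8α-isovaleroyloxy-longipin-2-ene-1,9α-diol F1. MnO2 in CH2Cl2 then oxidises only the allylic C1 carbinol, and the route is rejoined at 25.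

Step 3 may be slow with the hindered diene or give low or inverted enantioselection, since β-boryl enones are untested with this catalyst class. The catalyst antipode given is a prediction and must be checked at 13, where a wrong ring enantiomer appears as a second diastereomer. The fallback sets out from 3 and 6 and moves the enantiocontrol to a resolution by the chiral allylborane. Me2AlCl in CH2Cl2 at −78 °C gives 7 together with its enantiomer, methyl 2-[(1R,5R,6S)-6-acetyl-3-methyl-5-Bpin-cyclohex-2-en-1-yl]-2-methylpropanoate F2. Steps 4 and 5 are run on the racemate and give, beside 8 and 9, the enantiomeric isopropenyl ester F3 and the enantiomeric aldehyde F4. Step 6 is reagent-controlled, so it converts the racemic aldehyde through 12 and the borinate of the other series F5 into 13 and the diastereomeric (3S,4S)-alcohol on the enantiomeric ring F6. The two are separated by chromatography and the route is rejoined at 13, at the cost of half the material.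

Step 8 may stall because the vinyl group sits next to a neopentyl ester and a quaternary carbon, and a trisubstituted olefin must form. The fallback sets out from 13 and closes ring B before the bulky ester is installed. Second-generation Hoveyda–Grubbs catalyst in toluene at 80 °C gives 8α-(methoxymethoxy)-1α-Bpin-4,10-seco-longipina-3,9-dien-7β-ol F7. This is then acylated with LiN(SiMe3)2 and 14 as in step 7, and the route is rejoined at 16.

**Further compounds**

F1 | step 14 | 7β-angeloyloxy-8α-isovaleroyloxy-longipin-2-ene-1,9α-diol (C1 as in 21) | C/C=C(/C)C(=O)O[C@@H]1[C@@H](OC(=O)CC(C)C)[C@@H](O)[C@@]2(C)[C@@H]3[C@@H](O)C=C(C)[C@H]2[C@@H]3C1(C)C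
F2 | step 3 | methyl 2-[(1R,5R,6S)-6-acetyl-3-methyl-5-Bpin-cyclohex-2-en-1-yl]-2-methylpropanoate (enantiomer of 7) | CC(=O)[C@H]1[C@H](B2OC(C)(C)C(C)(C)O2)CC(C)=C[C@H]1C(C)(C)C(=O)OC
F3 | step 3 | methyl 2-methyl-2-[(1R,5R,6S)-3-methyl-6-(prop-1-en-2-yl)-5-Bpin-cyclohex-2-en-1-yl]propanoate (enantiomer of 8) | C=C(C)[C@H]1[C@H](B2OC(C)(C)C(C)(C)O2)CC(C)=C[C@H]1C(C)(C)C(=O)OC
F4 | step 3 | 2-methyl-2-[(1R,5R,6S)-3-methyl-6-(prop-1-en-2-yl)-5-Bpin-cyclohex-2-en-1-yl]propanal (enantiomer of 9) | C=C(C)[C@H]1[C@H](B2OC(C)(C)C(C)(C)O2)CC(C)=C[C@H]1C(C)(C)C=O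
F5 | step 3 | diisopinocampheylborinate of F6 (not isolated) | C=C(C)[C@H]1[C@H](B2OC(C)(C)C(C)(C)O2)CC(C)=C[C@H]1C(C)(C)[C@H](OB([C@H]3C[C@H]4C[C@@H]([C@@H]3C)C4(C)C)[C@H]3C[C@H]4C[C@@H]([C@@H]3C)C4(C)C)[C@@H](OCOC)C=C
F6 | step 3 | (3S,4S)-4-(methoxymethoxy)-2-methyl-2-[(1R,5R,6S)-3-methyl-6-(prop-1-en-2-yl)-5-Bpin-cyclohex-2-en-1-yl]hex-5-en-3-ol | C=C(C)[C@H]1[C@H](B2OC(C)(C)C(C)(C)O2)CC(C)=C[C@H]1C(C)(C)[C@H](O)[C@@H](OCOC)C=C
F7 | step 8 | 8α-(methoxymethoxy)-1α-Bpin-4,10-seco-longipina-3,9-dien-7β-ol | O[C@@H]1[C@@H](OCOC)C=C(C)[C@@H]2[C@@H](B3OC(C)(C)C(C)(C)O3)CC(C)=C[C@@H]2C1(C)C
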